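In a closed stirred flask, Monday's run shows G down to 1% by 0.500 d, yet oak and cedar each spread one charge over 4.00 d.

| flask | G | E | remark | time |
|---|---|---|---|---|
| Monday's | 0.10 M | 1.8 equiv | run made earlier |  |
| Sunday's | 0.14 M | 1.8 equiv | run made earlier |  |
| Wednesday's | 0.22 M | 1.8 equiv | run made earlier |  |
| Saturday's | 0.10 M | 0.90 equiv | run made earlier |  |
| oak | 0.10 M | 1.80 equiv (fed, over 4.00 d) | all but E at the start; E goes in evenly over 4.00 d, the run ends at 4.0 d | 4.0 d |
| cedar | 0.10 M (fed, over 4.00 d) | 1.80 equiv | a stirred flask in which G is dosed at a steady rate over 4.00 d without added volume, worked up at 4.0 d | 4.0 d |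
| elm | 0.10 M | 1.80 equiv | everything together in a closed stirred flask, run for 4.0 d | 4.0 d |
| ash | 0.10 M | 1.80 equiv | a single well-mixed tank run continuously and read at steady state, 4.0 d in it on average |  |

| run | time / d | D / % | X / % | G / % |
|---|---|---|---|---|
| Monday's | 0.333 | 38 | 62 | 6 |
| Monday's | 0.500 | 36 | 64 | 1 |
| Monday's | 0.833 | 36 | 64 | 0 |
| Monday's | 1.04 | 34 | 64 | 0 |
| Monday's | 1.67 | 37 | 63 | 0 |
| Monday's | 2.50 | 35 | 63 | 0 |
| Monday's | 4.00 | 36 | 64 | 0 |
| Sunday's | 0.167 | 42 | 46 | 12 |
| Sunday's | 0.500 | 44 | 57 | 3 |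
| Sunday's | 0.833 | 44 | 56 | 0 |
| Sunday's | 1.25 | 46 | 59 | 1 |
| Sunday's | 2.08 | 42 | 58 | 1 |
| Sunday's | 2.50 | 43 | 59 | 1 |
| Sunday's | 3.00 | 46 | 57 | 1 |
| Wednesday's | 0.167 | 51 | 40 | 9 |
| Wednesday's | 0.500 | 57 | 44 | 2 |
| Wednesday's | 0.833 | 52 | 46 | 0 |
| Wednesday's | 1.25 | 55 | 47 | 0 |
| Wednesday's | 2.08 | 57 | 46 | 1 |
| Wednesday's | 2.50 | 54 | 48 | 0 |
| Wednesday's | 3.00 | 54 | 46 | 2 |
| Saturday's | 0.250 | 20 | 70 | 12 |
| Saturday's | 0.500 | 18 | 76 | 1 |
| Saturday's | 0.833 | 18 | 81 | 0 |
| Saturday's | 1.67 | 20 | 80 | 0 |
| Saturday's | 3.00 | 20 | 79 | 0 |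

(each reading ± 1.5 percentage points)

- the stated concentrations are those of everything mixed, before any reaction; amounts are the same in each set-up
- the numbers in the tables scatter by 1.5 percentage points (one standard deviation)
- the feed brings no volume worth counting
- the earlier runs were made in a closed, stirred flask

- the set-up with the highest share of D in all that became D or X, at the outlet or at the end ("none" if the first two lie within 2 percentage points) (oak / cedar / elm / ash / none)
- share of D in all that became D or X, at the outlet or at the end, oak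
- share of D in all that became D or X, at the outlet or at the end, cedar
- share of D in all that became D or X, at the outlet or at the end, elm
- share of D in all that became D or X, at the outlet or at the end, ash

Count G's lifetimes first. Take the decay from Monday's first row, then keep the part that goes to X, which is how G behaves with cE near zero, as early in oak:

k = 8.45 d⁻¹, of which X takes kX = 5.41 d⁻¹

Next read a selectivity factor, D/X per cE as charged, from Monday's plateau:

s = 3.12 L mol⁻¹

Wednesday's run reads 2.96 L mol⁻¹, so keep s.

In oak, E enters at r = 0.0450 M d⁻¹; reckon cE as climbing at that rate while G decays at kX. Take the mean cE that a G meets before it goes, cE,met = r/kX: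

cE,met = 0.00832 M

oak share = 2.53%

The weak link is E's own fate, and the tables carry no E. Oak's reckoning leans on E over about 1/kX = 0.185 d, shorter than the 0.500 d by which Monday's run reads G at 1%. Cedar's dosing lasts 4.00 d and ash holds its contents 4.0 d on average, both longer than that, so give them no number. Commit to oak at 2.53% and to elm, which is Monday's recipe, at 36.0%.

The forecast says none, with oak 2.6%, cedar 36%, elm 36% and ash 34%, holding of cedar that “Dosing G changes nothing”.

The flask gives elm as best: oak 1.63%, cedar 1.95%, elm 35.2%, ash 3.73%.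

    G + E → D (k = 1.70 L mol⁻¹ h⁻¹)
    G → X (k = 0.310 h⁻¹)
    E → Q (k = 0.250 h⁻¹)

E's half-life by E → Q, 0.12 d in oak, stands far below the dosing time of 4.00 d, and cedar reads E at 0% by 2.00 d, with D at 1.89%. Oak's computed share lies under my 2.53%; as a ratio it is D/X = 0.0165, to be set beside cE,met = 0.00832 M.

Now charge oak with 7.20 equiv of E. Then cE,met is 0.0333 M, 4.00 times oak's, and scaling oak's D/X by that gives 6.20%. The computed share is 6.00%.

The readings stem from a simulated flask with made-up constants; scatter was added.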